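By 25.0 min the delta run held less substrate than the beta run, 46% against 73%, and delta had 5.4 equiv of reagent where beta had 0.77 equiv. From these runs I had to rank the new flasks.

all flasks: substrate 10 mM

| charge | reagent | other conformer | remark | time |
|---|---|---|---|---|
| beta | 0.77 equiv | 0.25 equiv | run made earlier |  |
| delta | 5.4 equiv | 0.25 equiv | run made earlier |  |
| Saturday's | 2.70 equiv | 0.250 equiv |  | 50 min |
| Wednesday's | 2.00 equiv | 0.250 equiv |  | 50 min |
| Monday's | 1.30 equiv | 0.250 equiv |  | 50 min |
| Friday's | 4.00 equiv | 0.250 equiv |  | 50 min |
| Sunday's | 8.00 equiv | 0.250 equiv |  | 50 min |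
| Thursday's | 6.00 equiv | 0.250 equiv |  | 50 min |

| run | time / min | target / % | substrate / % |
|---|---|---|---|
| beta | 1.33 | 0 | 83 |
| beta | 4.00 | 1 | 81 |
| beta | 8.00 | 0 | 80 |
| beta | 10.0 | 2 | 78 |
| beta | 15.0 | 5 | 82 |
| beta | 20.0 | 4 | 79 |
| beta | 25.0 | 4 | 73 |
| delta | 1.33 | 2 | 79 |
| delta | 4.00 | 4 | 73 |
| delta | 8.00 | 11 | 67 |
| delta | 10.0 | 16 | 63 |
| delta | 15.0 | 17 | 57 |
| delta | 20.0 | 22 | 50 |
| delta | 25.0 | 27 | 46 |

(standard deviation of a reading: 2 percentage points)

- the earlier runs were read with a standard deviation of 2 percentage points
- in a conversion other conformer counts as not yet reacted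

1. the flasks put in order of amount of target, in percent of the substrate and other conformer together charged, best first, at 50 min (Saturday's / Wednesday's / Monday's / Friday's / Sunday's / Thursday's)
2. the same order at 6.0 h (Saturday's / Wednesday's / Monday's / Friday's / Sunday's / Thursday's)
3. the amount of target, in percent of the substrate and other conformer together charged of the flask you put first, at 50 min
4. the amount of target, in percent of the substrate and other conformer together charged of the flask you put last, at 50 min

Substrate began at 80.0% of the charge. Its fall to the last delta reading gave a pseudo-first-order rate of 0.0221 /min. I scaled this with the reagent and wrote τ for the inverse of the rate, the time scale of substrate loss. The ladder ran from Sunday's to Monday's: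

τ, Sunday's = 30.5 min, shorter than the 50 min allowed
τ, Monday's = 188 min, longer than the 50 min allowed

With reagent held at its charge, the substrate lost by 50 min was 64.5% of the charge in Sunday's and 18.7% in Monday's. Counting one reagent per substrate lost, that used 10.1% and 18.0% of their reagent. So I went round once more with the mean reagent in each flask, taking off half of what was used, in delta too:

delta 5.19; Sunday's 7.60; Monday's 1.18
loss: Sunday's 64.2%; Monday's 17.8%

The target share, the target found per substrate lost, read 73.9%, 73.3% and 79.4% in delta from 15.0 min on. With each reading carrying a standard deviation of 2 percentage points, I read no trend in these shares and could not tell from them whether reagent consumes target, so I assumed one constant share and pooled them into 75.9%. That gave me 48.7% in Sunday's and 13.5% in Monday's. On that assumption I ranked the flasks by reagent, most first, at both times.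

The forecast differed: Thursday's > Friday's > Sunday's > Saturday's > Wednesday's > Monday's, with 34% (28% to 41%) first and 16% (12% to 20%) last. At 6.0 h it gave Monday's > Wednesday's > Saturday's > Friday's > Thursday's > Sunday's, since “less reagent wins and the order reverses”.

The flasks gave Sunday's > Thursday's > Friday's > Saturday's > Wednesday's > Monday's at 50 min, from 41.2% down to 11.7%, and Sunday's > Thursday's > Friday's > Saturday's > Wednesday's > Monday's at 6.0 h.

    substrate ⇌ other conformer (K = 0.160, k = 2.20 × 10⁻⁴ /s)
    substrate + reagent ⇌ target (K = 34.0 /M, k = 0.00770 /M/s)
    reagent + other conformer → isomer of the product A (k = 0.0310 /M/s)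
    target ⇌ isomer of the product B (K = 0.190, k = 0.00280 /s)

Target and isomer of the product B relaxed into each other with a half-life of 0.659 min in Monday's, shorter than the 50 min. Sunday's had lost 59 points of substrate by 50.0 min, and the target share turns that into 44.6%, against the 41.2% found. Friday's had lost 41 points, so the same share gives 31.2%, against 28.2%.

(The readings were computed from invented constants; noise was put on by code.)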